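all flasks: substrate 0.50 M; free catalyst 45 mM

|  | reagent | temperature | remark | time |
|---|---|---|---|---|
| noon | 0.14 M | 35 °C | run made earlier |  |
| summer | 0.24 M | 50 °C | run made earlier |  |
| violet | 0.350 M |  | at 60 °C until 5.0 min, from then on at 40 °C | 25 min |
| amber | 0.200 M |  | at 40 °C throughout | 80 min |

| run | time / min | target / % | substrate / % |
|---|---|---|---|
| noon | 3.00 | 1.0 | 97.6 |
| noon | 8.00 | 3.8 | 94.7 |
| noon | 15.0 | 6.7 | 91.7 |
| noon | 20.0 | 8.9 | 90.2 |
| noon | 30.0 | 11.0 | 87.7 |
| noon | 40.0 | 12.9 | 86.8 |
| summer | 1.50 | 1.6 | 96.4 |
| summer | 2.50 | 2.9 | 95.0 |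
| summer | 5.00 | 7.1 | 92.2 |
| summer | 8.00 | 9.3 | 90.2 |
| summer | 12.0 | 10.9 | 88.5 |
| summer | 20.0 | 13.3 | 86.4 |

(readings scatter by 0.3 percentage points)

- target is meant together with its crystals
- solid, in amounts per volume of the solution: crystals
- steps under discussion: reagent + free catalyst <-> catalyst intermediate A; crystals <-> target; substrate + catalyst intermediate A <-> catalyst intermediate B; catalyst intermediate B -> free catalyst + target; catalyst intermediate A -> spent catalyst; 2 reagent -> self-condensation product

- which of the two ends with the higher amount of target, in percent of the substrate charged ("neither" if they lie within 2 percentage points) (violet / amber / neither)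
- target at the end, in percent of the substrate charged, violet
- target at the end, in percent of the substrate charged, amber

Turn percent into molarity first, which is easy: the noon run's last reading, 12.9% target at 40.0 min, is 0.0645 M, and the summer run's, 13.3% at 20.0 min, is 0.0665 M. But the summer run got 0.100 M more reagent than the noon run, and its target stands 0.00200 M higher. So what else can reagent do? Each target takes one reagent, through catalyst intermediate A, and the steps offer reagent two other exits: two reagent condensing, and catalyst intermediate A turning into spent catalyst.

In violet and amber, reagent (0.350 M, 0.200 M) is charged below substrate (0.50 M), so it is the limiting reagent, and you should count target against it. Call the reagent share the target formed per reagent charged: the last readings give 46.1% for the noon run at 35 °C and 27.7% for the summer run at 50 °C.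

My own reckoning freezes this share on a straight line in temperature, though the two runs also differ in charge. For amber at 40 °C the line gives 40.0%, which is 16.0% of the substrate. Violet I treat as a flask at 60 °C throughout, since the summer run made more by 8.00 min, 9.3%, than after that, 4 percentage points. The line, carried past the summer run's temperature, then gives 15.5%, or 10.8% of the substrate. So I expect amber ahead by 5.2 points, beyond the margin.

The forecast said 14.5% for violet and 16% for amber, so neither, holding that “catalyst death through intermediate A sets the yield”; my violet lies lower.

The flasks give 12.5% for violet and 17.2% for amber, so amber ends higher.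

    reagent + free catalyst ⇌ catalyst intermediate A (K = 1.90 M⁻¹, k = 0.740 M⁻¹ s⁻¹, Ea = 64.0 kJ mol⁻¹, ΔH = −27.0 kJ mol⁻¹)
    crystals ⇌ target, rate k2*(cs2 - [target]) while solid is left; crystals form when [target] > cs2 (solubility = 0.240 M, k = 0.0120 s⁻¹)
    substrate + catalyst intermediate A ⇌ catalyst intermediate B (K = 17.0 M⁻¹, k = 0.0780 M⁻¹ s⁻¹, Ea = 52.0 kJ mol⁻¹, ΔH = −10.0 kJ mol⁻¹)
    catalyst intermediate B → free catalyst + target (k = 0.0360 s⁻¹, Ea = 80.0 kJ mol⁻¹)
    catalyst intermediate A → spent catalyst (k = 0.00330 s⁻¹, Ea = 91.0 kJ mol⁻¹)
    2 reagent → self-condensation product (k = 0.0370 M⁻¹ s⁻¹, Ea = 74.0 kJ mol⁻¹)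
    (constants at 60 °C)

In violet the self-condensation product stands at 0.134 M after 5.00 min and at 0.136 M at the end, which holds 77.7% of the charged reagent. The reagent share comes to 17.9% in violet and 43.0% in amber, against 46.1% in the noon run. Amber stopped at 20 min stands at a share of 29.2%, with 13% of its reagent still unbound.

The runs were computed with constants of no real substance; the scatter is artificial.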